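**Small charge.** A small charge of stray impurity, 1.4 mM, stood against a catalyst loading of 2.5 mol%, and I had to decide whether to run the flask as written or change it first.

| flask | substrate | gas phase | protic impurity | free catalyst | stray impurity | remark | time |
|---|---|---|---|---|---|---|---|
| south-east | 0.050 M | 4.9 mM (held) | 0.025 M | 1.7 mol% | 1.4 mM | run made earlier |  |
| east | 0.050 M | 4.9 mM (held) | 0.025 M | 3.8 mol% | 1.4 mM | run made earlier |  |
| flask | 0.050 M | 4.9 mM (held) | 0.0250 M | 2.5 mol% | 1.4 mM |  | 8.0 h |

| run | time / h | target / % |
|---|---|---|
| south-east | 1.00 | 3.4 |
| south-east | 3.00 | 2.0 |
| south-east | 5.00 | 1.7 |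
| south-east | 8.00 | 2.3 |
| east | 0.667 | 8.9 |
| east | 1.33 | 21.3 |
| east | 3.00 | 46.3 |
| east | 8.00 | 92.1 |

(each reading ± 1 percentage point)

- target at 8.0 h, in percent of the substrate charged
- the change that raises the amount of target at 8.0 h, in percent of the substrate charged most ("none" if none brings more than 2 percentage points) (dawn / spring / summer / none)
- amount of target at 8.0 h, in percent of the substrate charged, after summer

- at the start none of the gas phase is in solution

- dawn: doubling the transfer coefficient of the gas phase, all else as stated
- spring: doubling the saturation concentration of gas phase, all else as stated
- summer: doubling the amount of free catalyst, all else as stated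

**The margin.** The south-east run stayed flat, averaging 2.35% from 1.00 h on, while the east run climbed to 92.1% at 8.00 h, and the two differed in their catalyst loading. I read this as the stray impurity destroying free catalyst one for one, which makes equal concentrations the zero of the scale. The flask's margin m came to −0.150 mM, that is, the free catalyst charged less the stray impurity charged, both as concentrations. South-east had −0.550 mM and east 0.500 mM.

**The decision.** The flask as written held less catalyst than stray impurity, so I expected it to stall with 10.7% of its stray impurity left. Its margin stood higher than south-east's, so I put its plateau above that run's, without a sharper figure. Dawn and spring leave m unchanged, so I chose summer, which gives 1.10 mM, twice east's margin, and I expected more target than east's 92.1%.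

**The forecast.** The forecast, unlike my reckoning, kept the flask at the background, 2.4%, saying “it should also be dead”, and it named summer as best, with 97% after it.

**The result.** The flask gave 8.83%. The best change was summer, which gained 91 percentage points and reached 99.7%, against 8.2 points for spring and 4.5 points for dawn.

    gas phase ⇌ dissolved gas, rate k1*(csat - [dissolved gas]) (kL = 2.00 h⁻¹)
    free catalyst + stray impurity → spent catalyst (k = 12000 M⁻¹ h⁻¹)
    2 substrate → self-condensation product (k = 0.00240 M⁻¹ h⁻¹)
    dissolved gas + protic impurity → quenched reagent (k = 13.0 M⁻¹ h⁻¹)
    substrate + dissolved gas + free catalyst → free catalyst + target (k = 5.00 × 10⁵ M⁻² h⁻¹)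

**Margin again.** In the flask, free catalyst fell from 3.22% at 0.800 h to 0% at 8.00 h, and target stood at 8.82% at 4.00 h and at 8.83% at 8.00 h. Stray impurity left at 8.00 h was 11%, against my 10.7%. The neighbouring flask, charged with 10 mol% of free catalyst, has a margin of 3.60 mM, which leaves 72.0% of its catalyst free. At 8.00 h that flask held 72.0% free catalyst and 0% stray impurity, and its target stood at >99.9%.

The runs were generated by integration from invented constants; scatter was added.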